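(The runs are calculated for an exercise, noise included.)

How far has the substrate gone at the asked time, once a pairing side reaction is allowed for?

all flasks: substrate 14 mM (fed, over 20 min)

| flask | acid | remark | time |
|---|---|---|---|
| midnight | 0.42 mM | the very flask that is asked about, followed so far |  |
| winter | 0.63 mM | run made earlier |  |
| flask | 0.420 mM |  | 50 min |

| run | time / min | substrate / % | target / % |
|---|---|---|---|
| midnight | 1.50 | 7.2 | 0.4 |
| midnight | 3.00 | 14.7 | 1.3 |
| midnight | 5.00 | 22.8 | 2.2 |
| midnight | 6.00 | 26.9 | 2.6 |
| midnight | 8.00 | 33.2 | 6.2 |
| midnight | 10.0 | 39.3 | 8.2 |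
| winter | 3.00 | 14.5 | 1.0 |
| winter | 5.00 | 20.9 | 3.2 |
| winter | 8.00 | 30.4 | 7.4 |
| winter | 12.0 | 40.0 | 15.1 |
| winter | 20.0 | 51.4 | 34.1 |
| winter | 40.0 | 17.9 | 61.4 |

(scatter of a reading: 0.5 percentage points)

- part of the substrate that has reacted at 50 min
- pH of the solution at 50 min

- acid is the free proton; pH is minus the decimal logarithm of its molar concentration
- a reading or a percentage of target counts all its forms, free or not
- what has gone from substrate into another species counts as reacted, even if it can come back
- percentages count the whole charge, also what has not yet gone in
- a reading of substrate is of its free form alone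

In the winter run at 12.0 min, substrate and target readings fell short of the dosed share by 4.90%. I read this gap as a pair of substrate with target, counted once in the target reading, and neglected other losses that early. Taking the pairing as a pre-equilibrium, I reckoned 85.8 M⁻¹ for [pair]/([substrate][free target]), which I called the pairing quotient.

For the midnight flask, the loss up to 10.0 min gave an apparent constant of 0.0545 min⁻¹, so about 60.9% stood free at the end of the feed. I assumed the later fall scales with acid, so the winter tail gave 0.0352 min⁻¹ for this flask. My reckoning was 78.8% reacted. For the pH I took the acid as staying at its charge.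

The forecast, lower than mine, gave 75% and pH 3.5: "so about 75 % has reacted".

The flask gave 81.8% and pH 3.38.

    substrate → weak acid + target (k = 6.85 × 10⁻⁵ s⁻¹)
    substrate + target → side product (k = 0.0231 M⁻¹ s⁻¹)
    substrate + target ⇌ idle adduct, settled at all times (K = 83.0 M⁻¹)
    substrate + acid → weak acid + acid + target (k = 1.29 M⁻¹ s⁻¹)
    crystals ⇌ weak acid, rate k5*(cs5 - [weak acid]) while solid is left; crystals form when [weak acid] > cs5 (solubility = 0.340 mM, k = 0.0266 s⁻¹)
    weak acid ⇌ conjugate base + acid, settled at all times (K = 7.90 × 10⁻⁸ M)

At 23.8 min, the half-life of substrate by the step to side product was 170 min, long against 50 min. At 50.0 min, its half-life by the acid step was 21 min. The pair is the idle adduct, which counts twice in a percentage. With the flask's substrate and free target at 50.0 min, the pairing quotient gives 20.8% of idle adduct, and the flask holds 20.1%. In the neighbour flask with 0.10 mM of acid, it gives 22.2%, and that flask holds 21.5%.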